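Ring B is cut at the two bonds of C1, the doubly benzylic methine that joins C2, C8a of ring A and ring C, so C1 and ring C arrive together as one aryl aldehyde. In a single flask an auxiliary-controlled boron aldol addition forms C1–C2 and fixes C2. Acid then ionises the C1–O bond and the electron-rich C8a closes ring B, setting C1 trans to C2. The precursor is the (S)-4-benzyloxazolidinone imide of the E Stobbe half-ester of the same aldehyde, whose alkene geometry holds ring A next to C2. Reductive removal of the auxiliary and debenzylation finish the synthesis.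

Key step: step 3

Assumption: 1 is taken as a catalogue chemical, and lignan numbering is used throughout (C1 bears ring C, C2 the hydroxymethyl or acyl group, C3 the ester; ring A is the fused arene C4a–C8a, ring B the new carbocycle).

Step 1
Reactants: 1 4-benzyloxy-3,5-dimethoxybenzaldehyde; 2 dimethyl succinate
Product: 3 (E)-4-(4-benzyloxy-3,5-dimethoxyphenyl)-3-(methoxycarbonyl)but-3-enoic acid
Conditions: NaOMe, MeOH, reflux; then aq. HCl
Reagents that add atoms: none
Why: Stobbe condensation, in which the succinate enolate adds to 1, the aldolate closes to a paraconic ester lactone and E1cB opening delivers the unreactive carboxylate of the half-ester with ring A trans to the retained C3 ester (E alkene), the matching methoxide base ruling out ester exchange.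

Step 2
Reactants: 3 (E)-half-ester acid; 4 (S)-4-benzyl-2-oxazolidinone
Product: 6 (4S)-4-benzyl-3-[(E)-4-(4-benzyloxy-3,5-dimethoxyphenyl)-3-(methoxycarbonyl)but-3-enoyl]-1,3-oxazolidin-2-one, via mixed pivalic anhydride 5 (not isolated)
Conditions: PivCl, Et3N, THF, −20 °C; then LiCl, 4, −20 °C to rt
Reagents that add atoms: pivaloyl chloride, CC(C)(C)C(=O)Cl (its acyl group sits in 5 only and leaves again before 6)
Why: N-acylation of an oxazolidinone through a mixed pivalic anhydride under LiCl/Et3N activation, where the tert-butyl group steers the lithium-coordinated nitrogen to the less hindered acyl carbon and the absence of a strong base leaves the doubly activated C2 methylene, the E alkene and the stereocentre of 4 unchanged.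

Step 3
Reactants: 6 Stobbe imide; 1 4-benzyloxy-3,5-dimethoxybenzaldehyde
Product: 9 methyl (1S,2R)-7-benzyloxy-1-(4-benzyloxy-3,5-dimethoxyphenyl)-6,8-dimethoxy-2-[(4S)-4-benzyl-2-oxo-1,3-oxazolidine-3-carbonyl]-1,2-dihydronaphthalene-3-carboxylate, via boron dienolate 7 (not isolated), via boron aldolate 8 (not isolated)
Conditions: Bu2BOTf, iPr2NEt, CH2Cl2, −78 to 0 °C; 1 (1.0 equiv), −78 to 0 °C; then CF3CO2H (excess), 0 °C to rt; aq. NaHCO3
Reagents that add atoms: Bu2BOTf (dibutylboron trifluoromethanesulfonate), CCCCB(CCCC)OS(=O)(=O)C(F)(F)F (its Bu2B group sits in 7 and 8 only and leaves again before 9)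
Why: Soft enolisation with Bu2BOTf/iPr2NEt removes a proton from C2, the only CH acid flanked by the imide carbonyl and the C3=C4 acrylate, and gives the Z(O) boron dienolate 7, which adds to 1 through its α-carbon in a closed Zimmerman–Traxler chair (Evans syn-aldol addition, as known for crotonate-derived dienolates) to form C1–C2 in 8. C2 is controlled by the auxiliary, since with the imide dipoles opposed the aldehyde reaches the enolate face remote from the 4-benzyl group, which corresponds to 2R in 9. CF3CO2H, added only after the aldehyde is consumed, protonates the aldolate oxygen, and C1–O heterolysis releases Bu2BOH and a C1 cation stabilised by the trialkoxyphenyl ring C, the closest known reaction being the acid-mediated cycloalkylation of 2-(α-hydroxybenzyl) benzylidenesuccinates to 1-aryl-1,2-dihydronaphthalenes. Ring B closes by an intramolecular Friedel–Crafts alkylation, a six-membered closure that is exo at C1 (6-exo-trig on the quinoid form of the cation), in which C8a (ortho to the C8 and para to the C6 methoxy group) is within reach because the E alkene places ring A cis to C2, and no regioisomer can arise because both ortho positions of ring A are equivalent. C1 is planar after ionisation, so either carbinol epimer would converge, and it is reset under substrate control by C2, because in the closing half-chair the C1 aryl escapes the C8 methoxy group and the C2 acyl escapes the C3 ester only when both are pseudo-axial, which is the trans (1S,2R) arrangement. The selectivities needed are α over γ attack of the dienolate (secured by the cyclic boron transition state and by retention of the cinnamate conjugation) and ring closure over proton loss from C2 or lactonisation on the C3 ester (secured by the proximity and double activation of C8a and by never setting the γ-hydroxy ester free under neutral or basic conditions).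

Step 4
Reactants: 9 cyclised imide
Product: 10 methyl (1S,2R)-7-benzyloxy-1-(4-benzyloxy-3,5-dimethoxyphenyl)-2-(hydroxymethyl)-6,8-dimethoxy-1,2-dihydronaphthalene-3-carboxylate
Conditions: LiBH4, MeOH (1 equiv to LiBH4), THF–Et2O, 0 °C; pH 7 buffer
Reagents that add atoms: none
Why: Reductive cleavage of an N-acyl oxazolidinone with LiBH4, in which the lithium-chelated exocyclic imide carbonyl is far more electrophilic than the C3 ester (deactivated by conjugation with the C3=C4 styrene unit), so two hydrides turn it into the C2 hydroxymethyl group and release 4 while C1 and C2 stay untouched in what is also the more stable trans arrangement.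

Step 5
Reactants: 10 bis-benzyl ether alcohol
Product: 11 methyl (1S,2R)-7-hydroxy-1-(4-hydroxy-3,5-dimethoxyphenyl)-2-(hydroxymethyl)-6,8-dimethoxy-1,2-dihydronaphthalene-3-carboxylate (target)
Conditions: BCl3, C6HMe5, CH2Cl2, −78 °C; then CHCl3–MeOH quench at −78 °C, aqueous work-up
Reagents that add atoms: none
Why: Lewis acid debenzylation with a cation scavenger, in which BCl3 binds the crowded benzylic ether oxygens and the departing benzyl cations are captured by the non-basic arene C6HMe5 in a Friedel–Crafts alkylation, which at −78 °C leaves the methyl ethers, the ester, the C3=C4 alkene (at risk under hydrogenolysis) and both stereocentres intact.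

Compound list
1 | 4-benzyloxy-3,5-dimethoxybenzaldehyde | O=Cc1cc(OC)c(OCc2ccccc2)c(OC)c1 | starting material
2 | dimethyl succinate | COC(=O)CCC(=O)OC | starting material
3 | (E)-4-(4-benzyloxy-3,5-dimethoxyphenyl)-3-(methoxycarbonyl)but-3-enoic acid | COC(=O)/C(CC(=O)O)=C/c1cc(OC)c(OCc2ccccc2)c(OC)c1 | intermediate
4 | (S)-4-benzyl-2-oxazolidinone | O=C1N[C@@H](Cc2ccccc2)CO1 | starting material
5 | mixed pivalic anhydride of 3 (E alkene) | COC(=O)/C(CC(=O)OC(=O)C(C)(C)C)=C/c1cc(OC)c(OCc2ccccc2)c(OC)c1 | intermediate
6 | (4S)-4-benzyl-3-[(E)-4-(4-benzyloxy-3,5-dimethoxyphenyl)-3-(methoxycarbonyl)but-3-enoyl]-1,3-oxazolidin-2-one | COC(=O)/C(CC(=O)N1[C@@H](Cc2ccccc2)COC1=O)=C/c1cc(OC)c(OCc2ccccc2)c(OC)c1 | intermediate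
7 | Z(O) dibutylboron dienolate of 6 (O–BBu2 on the former imide carbonyl, C3=C4 still E) | CCCCB(CCCC)O/C(N1[C@@H](Cc2ccccc2)COC1=O)=C\C(=C/c1cc(OC)c(OCc2ccccc2)c(OC)c1)C(=O)OC | intermediate
8 | dibutylboron syn-aldolate (open chain: C2 S, C1 S; C3=C4 E) | O=C(N1[C@@H](Cc2ccccc2)COC1=O)[C@@H](/C(C(=O)OC)=C\c1cc(OC)c(OCc2ccccc2)c(OC)c1)[C@H](OB(CCCC)CCCC)c1cc(OC)c(OCc2ccccc2)c(OC)c1 | intermediate
9 | methyl (1S,2R)-7-benzyloxy-1-(4-benzyloxy-3,5-dimethoxyphenyl)-6,8-dimethoxy-2-[(4S)-4-benzyl-2-oxo-1,3-oxazolidine-3-carbonyl]-1,2-dihydronaphthalene-3-carboxylate | COC(=O)C1=Cc2cc(OC)c(OCc3ccccc3)c(OC)c2[C@H](c2cc(OC)c(OCc3ccccc3)c(OC)c2)[C@H]1C(=O)N1[C@@H](Cc2ccccc2)COC1=O | intermediate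
10 | methyl (1S,2R)-7-benzyloxy-1-(4-benzyloxy-3,5-dimethoxyphenyl)-2-(hydroxymethyl)-6,8-dimethoxy-1,2-dihydronaphthalene-3-carboxylate | COC(=O)C1=Cc2cc(OC)c(OCc3ccccc3)c(OC)c2[C@H](c2cc(OC)c(OCc3ccccc3)c(OC)c2)[C@H]1CO | intermediate
11 | methyl (1S,2R)-7-hydroxy-1-(4-hydroxy-3,5-dimethoxyphenyl)-2-(hydroxymethyl)-6,8-dimethoxy-1,2-dihydronaphthalene-3-carboxylate | COC(=O)C1=Cc2cc(OC)c(O)c(OC)c2[C@H](c2cc(OC)c(O)c(OC)c2)[C@H]1CO | target

Total step count: 5. Longest linear sequence: 5 steps (1 → 3 → 6 → 9 → 10 → 11).

Steps most likely to fail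

Step 3. Both bond formations are known reaction types, but running them back to back in one flask has no direct counterpart on this substrate.
- The flask still holds the ammonium triflate and boron residues, so ionisation may be sluggish or diverted.
- The possible failures are buffering of the acid, proton loss from C2 of the cation (which would destroy the auxiliary-set centre), retro-aldol cleavage, or closure of the C1 oxygen onto the C3 ester.
- Fallback: the two bond formations are uncoupled. Setting out from 6 and 1, the boron aldol addition is run as above but ended with the customary oxidative work-up (pH 7 phosphate buffer, MeOH, H2O2, 0 °C), which cleaves 8 to the free syn-aldol carbinol F1.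
- After chromatography, F1 is cyclised on its own in dilute CH2Cl2 with CF3CO2H at 0 °C, the established carbinol cycloalkylation, and the route is rejoined at 9.

Step 4. The exocyclic carbonyl hangs pseudo-axially between the C1 aryl group and the C3 ester.
- Hydride may therefore attack the ring carbonyl of the auxiliary instead (endocyclic opening).
- If the reaction has to be forced, slow reduction of the ester or alkoxide-induced lactonisation may follow.
- Fallback: cleavage and reduction are separated. From 9, LiOH/H2O2 (THF–H2O, 0 °C) gives the C2 carboxylic acid F2, because the hydroperoxide anion prefers the exocyclic carbonyl even in hindered imides.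
- iBuOCOCl and N-methylmorpholine (THF, −15 °C) convert F2 into the mixed carbonic anhydride F3. NaBH4 (THF–MeOH, −15 to 0 °C) reduces F3 to 10 without touching the conjugated ester.

Step 5. The free hydroxymethyl group binds BCl3 and forces a larger excess of the Lewis acid.
- Two failures then become possible: Lewis acid-promoted closure of this alcohol onto the C3 ester, and chelation-assisted loss of a methyl ether next to a freshly formed boron phenoxide.
- Fallback: the order of the end-game is inverted so that the Lewis acid never meets the γ-hydroxy ester. From 9, BCl3/C6HMe5 (CH2Cl2, −78 °C) gives the bis-phenol imide F4.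
- LiBH4/MeOH (extra equivalents to cover the two phenols, THF, 0 °C, inert atmosphere) then cleaves the auxiliary reductively and delivers 11 directly.

Further compounds
F1 | step 3 | (4S)-4-benzyl-3-[(2S,3E)-4-(4-benzyloxy-3,5-dimethoxyphenyl)-2-[(S)-(4-benzyloxy-3,5-dimethoxyphenyl)(hydroxy)methyl]-3-(methoxycarbonyl)but-3-enoyl]-1,3-oxazolidin-2-one | O=C(N1[C@@H](Cc2ccccc2)COC1=O)[C@@H](/C(C(=O)OC)=C\c1cc(OC)c(OCc2ccccc2)c(OC)c1)[C@H](O)c1cc(OC)c(OCc2ccccc2)c(OC)c1
F2 | step 4 | (1S,2R)-7-benzyloxy-1-(4-benzyloxy-3,5-dimethoxyphenyl)-6,8-dimethoxy-3-(methoxycarbonyl)-1,2-dihydronaphthalene-2-carboxylic acid | COC(=O)C1=Cc2cc(OC)c(OCc3ccccc3)c(OC)c2[C@H](c2cc(OC)c(OCc3ccccc3)c(OC)c2)[C@H]1C(=O)O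
F3 | step 4 | isobutyl carbonic mixed anhydride of F2 (1S,2R) | COC(=O)C1=Cc2cc(OC)c(OCc3ccccc3)c(OC)c2[C@H](c2cc(OC)c(OCc3ccccc3)c(OC)c2)[C@H]1C(=O)OC(=O)OCC(C)C
F4 | step 5 | methyl (1S,2R)-7-hydroxy-1-(4-hydroxy-3,5-dimethoxyphenyl)-6,8-dimethoxy-2-[(4S)-4-benzyl-2-oxo-1,3-oxazolidine-3-carbonyl]-1,2-dihydronaphthalene-3-carboxylate | COC(=O)C1=Cc2cc(OC)c(O)c(OC)c2[C@H](c2cc(OC)c(O)c(OC)c2)[C@H]1C(=O)N1[C@@H](Cc2ccccc2)COC1=O
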